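Count the reagent in this flask first.

| flask | starting material | reagent | remark | time |
|---|---|---|---|---|
| Saturday's | 10 mM (fed, over 50 s) | 0.70 equiv | run made earlier |  |
| Friday's | 15 mM (fed, over 50 s) | 0.70 equiv | run made earlier |  |
| Sunday's | 20 mM (fed, over 50 s) | 1.4 equiv | run made earlier |  |
| flask | 20 mM (fed, over 50 s) | 0.700 equiv |  | 40 h |

| run | time / h | target / % | over-reaction product / % |
|---|---|---|---|
| Saturday's | 6.00 | 18.1 | 25.3 |
| Saturday's | 15.0 | 18.8 | 26.0 |
| Saturday's | 30.0 | 18.4 | 26.3 |
| Saturday's | 50.0 | 18.6 | 25.4 |
| Friday's | 4.00 | 28.5 | 20.2 |
| Friday's | 8.00 | 28.5 | 20.7 |
| Friday's | 20.0 | 28.5 | 20.0 |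
| Friday's | 50.0 | 28.3 | 20.5 |
| Sunday's | 4.00 | 38.6 | 50.8 |
| Sunday's | 8.00 | 38.0 | 51.4 |
| Sunday's | 20.0 | 39.0 | 50.4 |
| Sunday's | 50.0 | 39.2 | 51.0 |

(scatter of a reading: 0.5 percentage points)

- the reaction counts as stopped when no species that holds the starting material changes by six tenths of a point or more over the second half of the time

- the state of affairs at 40 h: stopped, and by what, or still going (it is still moving / all of the starting material has reacted / the reagent has run out first)
- amount of target at 40 h, in percent of the starting material charged
- amount of over-reaction product at 40 h, in percent of the starting material charged
- amount of target if the flask were left three thousand times as long, in percent of the starting material charged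

Let P be the target and O the over-reaction product, both in percent of the starting material charged. For the flask I set B = 70.0%, the reagent budget: the reagent charged, in percent of the starting material charged.

The runs form a ladder of times. The feed comes first: its 50 s ends long before Friday's first reading at 4.00 h.

The reagent count comes next. At that first reading, Friday's P + 2·O is 68.9% against a charge of 70.0%. Sunday's is 140% against 140%. So I read one reagent in each target and two in each over-reaction product, and for the flask I take the reagent as the limiting reagent.

The last rung is rest. Friday's target reads 28.5% there and 28.3% at 50.0 h, with a scatter of 0.5 percentage points. The flask's 40 h falls before Friday's last reading, so I expect the flask on this rung and commit to a line: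

P + 2·O = B

O = (B − P)/2

Starting material left = 100% − P − O

This line does not give the split between P and O, and I do not reckon that split. The forecast does: the reagent has run out first, with 34.5% target, 17.7% over-reaction product, and 34.5% target after the long wait. Its ground is “The plateaus are flat, so the reagent ran out and the products are stable.”

The simulation of the flask gives the reagent has run out first, with 35.9% target, 17.0% over-reaction product, and 35.9% target after the long wait.

    starting material + reagent + target → 2 target (k = 920 /M²/min)
    starting material + reagent → target (k = 0.0170 /M/min)
    reagent + target → over-reaction product (k = 4.20 /M/min)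

In the flask, reagent stands at 0% at 20.0 h and at 0% at 40.0 h. Its P + 2·O is 69.9% against B = 70.0%, and 47% of its starting material stays unreacted. The neighbour with 8.0 mM of starting material keeps the equivalents, so its B is also 70.0%. Its target is 12.2%, so the line gives O = 28.9%, and the neighbour shows 28.9%. The line leaves 58.9% of starting material, and the neighbour holds 59%.

The numbers in the tables are calculated for substances that don't exist, and the scatter is random.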